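Of the 3 questions you sent with your hunch, the first turned on a ratio and the other two on a count the runs did not show, so I reckoned the large part and treated that count as a correction.

| setting | Sunday's | Tuesday's | gamma | zeta |
|---|---|---|---|---|
| free monomer | 20 mM | 20 mM | 20 mM | 20 mM |
| initiator | 11 mol% | 15 mol% | 7.8 mol% | 12 mol% |
| remark | run made earlier | run made earlier |  |  |
| time |  |  | 25 min | 25 min |

| Sunday's: time / min | Sunday's: monomer in chains / % | Tuesday's: time / min | Tuesday's: monomer in chains / % |
|---|---|---|---|
| 2.00 | 8.9 | 1.00 | 3.6 |
| 4.00 | 24.5 | 1.50 | 7.6 |
| 6.00 | 38.7 | 3.00 | 21.3 |
| 8.00 | 49.6 | 5.00 | 38.1 |
| 10.0 | 55.5 | 8.00 | 55.8 |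
| 12.0 | 58.9 | 12.0 | 64.6 |

(each reading ± 0.5 percentage points)

- which of the two ends with the longer chains by the average number of monomer units in a chain (chains begun, living or dead) ("neither" if they lie within 10%) (gamma / zeta / neither)
- average number of monomer units in a chain (chains begun, living or dead) at the end, gamma
- average number of monomer units in a chain (chains begun, living or dead) at the end, zeta

- the average divides the monomer in chains by the number of chains begun, living and dead together
- the earlier runs do not show the number of chains; that part of a forecast is a guess

1. From Sunday's run to Tuesday's, the loading rose by a factor of 1.36, but the last reading of monomer in chains rose by a factor of 1.10, less than the loading. I therefore took Sunday's 58.9%, read at 12.0 min, as a stand-in for gamma and zeta.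

2. Monomer in chains divided by the initiator charged, the length if each initiator began one chain, gave 7.55 for gamma and 4.91 for zeta. This is my floor length, the theoretical number-average degree of polymerisation.

3. The correction was to divide the floor by the share of initiator used, the drop in c(initiator) over its charge. The runs did not show that share, but with equal shares gamma came out longer by a factor of 1.54, which is more than the margin.

4. The forecast said gamma, with 8 for gamma and 5.7 for zeta, above my floors, on the ground that “Incomplete initiation would raise both values”.

    living end + monomer in chains → dead end (k = 23.0 L mol⁻¹ min⁻¹)
    free monomer + living end → monomer in chains + living end, rate k2*[living end]*[free monomer] (k = 162 L mol⁻¹ min⁻¹)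
    free monomer + initiator → living end + monomer in chains (k = 5.53 L mol⁻¹ min⁻¹)

5. Gamma ended at 10.4 and zeta at 8.10. In gamma, half of the initiation turnover up to 25.0 min was done by 4.86 min, and 84% of the growth turnover up to that time was done by 12.5 min, with living end at 0.272 mM. At 25.0 min in gamma, living end stood at 0.0624 mM and 23% of the initiator charged remained. With each flask's own monomer in chains at the end, the floor over the used share gives 10.4 for gamma and 8.10 for zeta. The neighbour of gamma at 3.1 mol% initiator, with 46.4% in chains and 14% of its initiator left at the end, has a length by the same reckoning of 17.5.

The numbers in the tables are calculated with constants of no real substance; scatter was added.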